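**Plan**

- Retrosynthetic cuts: the C19 acetate and C15 ester (functional-group level), C8=C17 (methylenation of a C8 ketone), C12–C13 (coupling of a C9 vinyl group with the Z-iodoenoate), C4–C18 (enolate methylation), C9–C10 (ring B), then C9–C11 (aldol), C6–C7 (benzylic allylation) and aryl–C20 on a 6-methylsalicylate.
- Enabling feature: quaternary C10 (bearing C20) lies para to C3 and between C5 and C9, and C4 carries an oxidised carbon (C19). Ring A can therefore be a methyl 5-methylsalicylate whose phenoxide attacks an allyl terminus (C9) through C10.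
- Forward order: ring A is the arene from the start; ring B closes in step 13; ring A is then reduced (C1=C2, then C4=C5 with C4 methylation), C3 is deoxygenated, C19 reduced, the chain joined at C12–C13, and C17 and the acetate come last.
- Stereochemistry: C9 from the chiral iridium–phosphoramidite catalyst; C10 relative to C9 (chair-like closure); C5 from dissolving-metal protonation (trans fusion); C4 from α-face methylation anti to axial C20; 13Z from the iodoenoate with retention.

Key step: step 13

Remark: labdane numbering is used for all intermediates (ring carbons C1–C10, C18 = 4α-methyl, C19 = 4β-carbon, C20 = methyl on C10, C11/C12 on C9, C17 on C8); β is the face of C20; PMB = 4-methoxybenzyl; nor-labdane names carry the normal labdane configuration (5α-H, 9α-H, 10β-CH3).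

Assumption: the absolute sense of induction in step 13 is not predicted with certainty; the ligand L (binaphthol-derived N,N-bis(1-phenylethyl)phosphoramidite) is written as its (Sa,S,S) form and its mirror image is used if the first cyclisation should deliver ent-19.

**Route**

Step 1
Reactants: 1 2-hydroxy-6-methylbenzoic acid
Product: 2 methyl 2-hydroxy-6-methylbenzoate
Conditions: MeI, KHCO3, DMF, rt
Reagents that add atoms: iodomethane, CI
Why: Carboxylate O-alkylation (SN2 on MeI) should esterify the di-ortho-substituted acid, which resists Fischer esterification, while KHCO3 is too weak to ionise the hydrogen-bonded phenol.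

Step 2
Reactants: 2 methyl 2-hydroxy-6-methylbenzoate
Product: 3 methyl 3-bromo-6-hydroxy-2-methylbenzoate
Conditions: N-bromosuccinimide, MeCN, 0 °C → rt
Reagents that add atoms: N-bromosuccinimide, O=C1CCC(=O)N1Br
Why: Electrophilic aromatic bromination should go para to the hydroxyl group (also ortho to the ring methyl and meta to the ester), as in m-cresol-type phenols in polar solvent.

Step 3
Reactants: 3 methyl 3-bromo-6-hydroxy-2-methylbenzoate
Product: 4 methyl 3-bromo-6-[(4-methoxybenzyl)oxy]-2-methylbenzoate
Conditions: 4-methoxybenzyl chloride, K2CO3, DMF, 60 °C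
Reagents that add atoms: 4-methoxybenzyl chloride, COc1ccc(CCl)cc1
Why: Williamson etherification gives a PMB ether that tolerates the amide bases, palladium steps and silyl triflate ahead and can later be removed oxidatively without acid.

Step 4
Reactants: 4 methyl 3-bromo-6-[(4-methoxybenzyl)oxy]-2-methylbenzoate
Product: 5 methyl 6-[(4-methoxybenzyl)oxy]-2,3-dimethylbenzoate
Conditions: trimethylboroxine, Pd(dppf)Cl2 (cat.), K2CO3, 1,4-dioxane, 100 °C
Reagents that add atoms: trimethylboroxine, CB1OB(C)OB(C)O1
Why: Suzuki–Miyaura methylation of the aryl bromide places the future C20 on the carbon para to the oxygen, and the hindered ester should survive the carbonate base.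

Step 5
Reactants: 5 methyl 6-[(4-methoxybenzyl)oxy]-2,3-dimethylbenzoate; 6 allyl bromide
Product: 8 methyl 2-(but-3-en-1-yl)-6-[(4-methoxybenzyl)oxy]-3-methylbenzoate, via benzylic lithium compound 7 (not isolated)
Conditions: LiN(i-Pr)2, THF, −78 °C; then 6, −78 → −40 °C
Reagents that add atoms: none
Why: Lateral lithiation of an o-toluate: only the methyl group ortho to the ester gives an ester-stabilised benzylic anion, whose SN2 alkylation by allyl bromide forms C6–C7.

Step 6
Reactants: 8 methyl 2-(but-3-en-1-yl)-6-[(4-methoxybenzyl)oxy]-3-methylbenzoate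
Product: 9 methyl 6-[(4-methoxybenzyl)oxy]-3-methyl-2-(3-oxobutyl)benzoate
Conditions: PdCl2 (cat.), CuCl, O2 (1 atm), DMF/H2O, rt
Reagents that add atoms: water, O
Why: Tsuji–Wacker oxidation: Markovnikov oxypalladation of the terminal alkene by water should give the methyl ketone, placing the oxygen on C8 and leaving C9 as a methyl group for the aldol.

Step 7
Reactants: 9 methyl 6-[(4-methoxybenzyl)oxy]-3-methyl-2-(3-oxobutyl)benzoate; 10 (tert-butyldimethylsilyloxy)acetaldehyde
Product: 12 methyl 2-[6-(tert-butyldimethylsilyloxy)-5-hydroxy-3-oxohexyl]-6-[(4-methoxybenzyl)oxy]-3-methylbenzoate (racemic), via terminal lithium enolate 11 (not isolated)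
Conditions: LiN(i-Pr)2, THF, −78 °C; then 10, −78 °C
Reagents that add atoms: none
Why: Kinetic deprotonation of the methyl ketone at its methyl group followed by aldol addition forms C9–C11, and the di-ortho-substituted aryl ester should not be attacked at −78 °C.

Step 8
Reactants: 12 methyl 2-[6-(tert-butyldimethylsilyloxy)-5-hydroxy-3-oxohexyl]-6-[(4-methoxybenzyl)oxy]-3-methylbenzoate
Product: 14 methyl 2-[(4E)-6-(tert-butyldimethylsilyloxy)-3-oxohex-4-en-1-yl]-6-[(4-methoxybenzyl)oxy]-3-methylbenzoate, via mesylate 13 (not isolated)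
Conditions: MsCl, Et3N, CH2Cl2, 0 °C; then DBU, rt
Reagents that add atoms: none
Why: Mesylation and E1cB elimination complete the aldol condensation and should give the conjugated (E)-enone, the thermodynamically preferred geometry.

Step 9
Reactants: 14 methyl 2-[(4E)-6-(tert-butyldimethylsilyloxy)-3-oxohex-4-en-1-yl]-6-[(4-methoxybenzyl)oxy]-3-methylbenzoate
Product: 15 methyl 2-(2-{2-[(1E)-3-(tert-butyldimethylsilyloxy)prop-1-en-1-yl]-1,3-dioxolan-2-yl}ethyl)-6-[(4-methoxybenzyl)oxy]-3-methylbenzoate
Conditions: Me3SiOCH2CH2OSiMe3, Me3SiOTf (cat.), CH2Cl2, −78 → −20 °C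
Reagents that add atoms: 1,2-bis(trimethylsilyloxy)ethane, C[Si](C)(C)OCCO[Si](C)(C)C
Why: Noyori ketalisation (silyl triflate catalysis, aprotic, low temperature) should protect C8 as the dioxolane without moving the enone double bond, which Brønsted-acid ketalisation tends to shift.

Step 10
Reactants: 15 silyl ether ketal (as named in step 9)
Product: 16 methyl 2-(2-{2-[(1E)-3-hydroxyprop-1-en-1-yl]-1,3-dioxolan-2-yl}ethyl)-6-[(4-methoxybenzyl)oxy]-3-methylbenzoate
Conditions: Bu4NF, THF, 0 °C → rt
Reagents that add atoms: none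
Why: Fluoride desilylation frees the primary allylic alcohol; ketal, esters and PMB ether are inert to fluoride.

Step 11
Reactants: 16 allylic alcohol (as named in step 10)
Product: 17 methyl 2-(2-{2-[(1E)-3-[(methoxycarbonyl)oxy]prop-1-en-1-yl]-1,3-dioxolan-2-yl}ethyl)-6-[(4-methoxybenzyl)oxy]-3-methylbenzoate
Conditions: ClCO2Me, pyridine, CH2Cl2, 0 °C
Reagents that add atoms: methyl chloroformate, COC(=O)Cl
Why: O-acylation with the chloroformate gives the (E)-allyl methyl carbonate, the leaving group that releases methoxide as internal base on ionisation.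

Step 12
Reactants: 17 PMB-protected allyl carbonate (as named in step 11)
Product: 18 methyl 6-hydroxy-2-(2-{2-[(1E)-3-[(methoxycarbonyl)oxy]prop-1-en-1-yl]-1,3-dioxolan-2-yl}ethyl)-3-methylbenzoate
Conditions: DDQ, CH2Cl2/pH 7 buffer, 0 °C → rt
Reagents that add atoms: none
Why: Oxidative PMB cleavage (hydride abstraction by DDQ, hydrolysis of the oxocarbenium ion) should unmask the phenol under neutral conditions that spare the dioxolane, the carbonate and the alkene.

Step 13
Reactants: 18 methyl 6-hydroxy-2-(2-{2-[(1E)-3-[(methoxycarbonyl)oxy]prop-1-en-1-yl]-1,3-dioxolan-2-yl}ethyl)-3-methylbenzoate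
Product: 19 methyl (9R,10R)-8,8-ethylenedioxy-3-oxo-13,14,15,16,17,18-hexanorlabda-1,4,11-trien-19-oate (cross-conjugated dienone; 9β-vinyl; 10β-methyl)
Conditions: [Ir(cod)Cl]2 (cat.), ligand L (cat.), n-PrNH2 (catalyst activation), Cs2CO3, THF (0.02 M), 50 °C
Reagents that add atoms: none
Why: Proposed new method: the cyclometalated iridium–phosphoramidite complex ionises the allylic carbonate (CO2 and methoxide leave) and the caesium phenoxide attacks the substituted allyl terminus C9 through its para carbon C10, anti to the metal, which forms C9–C10 and turns ring A into a cross-conjugated 2,5-cyclohexadienone. The closest known reaction type is the iridium-catalysed intramolecular asymmetric allylic dearomatisation of phenols, which is known for phenols tethered at the para carbon (spiro-dienones) but has not been shown for a meta-tethered phenol closing onto a methyl-substituted para carbon to give a ring-fused dienone. Ring B closes in the 6-exo mode (attack at the internal allyl carbon leaves C11=C12 as the vinyl group), whereas attack at C12 would need an eight-membered ring. C9 is set by the ligand, which fixes the allyl face offered to the nucleophile, and C10 follows from a chair-like transition state with the vinyl group equatorial (9β-vinyl cis to 10β-methyl); a C10-epimeric diastereomer would be removed by chromatography, so that the enantiomeric purity of 19 rests on the C9 induction. The step needs attack through C10 and not through ester-bearing C4, both of which flank the tether: C4 is crowded by the ion-paired phenoxide oxygen and the ester while C10 has only C1–H and a methyl group as neighbours, para attack keeps the ester conjugated and leads to the more stable cross-conjugated dienone, and a loosely paired caesium phenoxide in dilute THF favours para over ortho C-alkylation. O-Allylation would need an eight- or ten-membered ring and C2 cannot reach the allyl unit.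

Step 14
Reactants: 19 dienone (as named in step 13)
Product: 20 methyl 8,8-ethylenedioxy-3-oxo-13,14,15,16,17,18-hexanorlabda-4,11-dien-19-oate
Conditions: [(Ph3P)CuH]6 (0.2 equiv), H2O (2 equiv), benzene/THF, rt
Reagents that add atoms: none
Why: Copper hydride conjugate reduction should deliver hydride to the unsubstituted β-carbon C1 of the disubstituted enone, while the tetrasubstituted C4=C5 bond (β-carbon C5 fully substituted, next to quaternary C10) and the isolated vinyl group are left.

Step 15
Reactants: 20 enone ester (as named in step 14)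
Product: 22 methyl 8,8-ethylenedioxy-3-oxo-13,14,15,16,17-pentanorlabd-11-en-19-oate (5α-H; 4α-methyl; 4β-ester), via lithium enolate 21 (not isolated)
Conditions: Li, NH3(l)/THF, t-BuOH (1 equiv), −78 °C; then MeI, −78 → −33 °C
Reagents that add atoms: iodomethane, CI
Why: Dissolving-metal reductive alkylation: protonation at C5 anti to the 10β-methyl should give the trans ring fusion, and MeI should enter the C3–C4 enolate from the α face, away from the axial 10β-methyl, so that the ester ends axial (β, future C19) and the new methyl equatorial (α, C18).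

Step 16
Reactants: 22 β-keto ester (as named in step 15)
Product: 23 methyl 8,8-ethylenedioxy-3β-hydroxy-13,14,15,16,17-pentanorlabd-11-en-19-oate
Conditions: NaBH4, MeOH, 0 °C
Reagents that add atoms: none
Why: Borohydride reduction takes the ketone and not the ester, hydride arriving from the less hindered α face to give the equatorial 3β-alcohol, whose configuration does not matter because C3 is deoxygenated next.

Step 17
Reactants: 23 3β-alcohol (as named in step 16)
Product: 24 methyl 8,8-ethylenedioxy-3β-[(1H-imidazol-1-ylcarbonothioyl)oxy]-13,14,15,16,17-pentanorlabd-11-en-19-oate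
Conditions: 1,1'-thiocarbonyldiimidazole, DMAP (cat.), ClCH2CH2Cl, 70 °C
Reagents that add atoms: 1,1'-thiocarbonyldiimidazole, S=C(n1ccnc1)n1ccnc1
Why: Thioacylation of the hindered secondary alcohol under neutral conditions prepares the radical deoxygenation without exposing the β-hydroxy ester to an alkoxide (retro-aldol).

Step 18
Reactants: 24 imidazolyl thiocarbamate (as named in step 17)
Product: 25 methyl 8,8-ethylenedioxy-13,14,15,16,17-pentanorlabd-11-en-19-oate
Conditions: Bu3SnH, AIBN (cat.), toluene, 100 °C
Reagents that add atoms: none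
Why: Barton–McCombie deoxygenation: the stannyl radical adds to C=S, the C3–O bond fragments and the secondary radical is reduced by Bu3SnH faster than it can rearrange, while the remote unactivated vinyl group should not be hydrostannylated.

Step 19
Reactants: 25 ester (as named in step 18)
Product: 26 8,8-ethylenedioxy-13,14,15,16,17-pentanorlabd-11-en-19-ol
Conditions: LiAlH4, THF, 0 °C → reflux
Reagents that add atoms: none
Why: Hydride reduction of the hindered axial ester gives the primary alcohol at C19; ketal and vinyl group are inert to LiAlH4.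

Step 20
Reactants: 26 8,8-ethylenedioxy-13,14,15,16,17-pentanorlabd-11-en-19-ol; 27 ethyl (Z)-3-iodobut-2-enoate
Product: 29 ethyl (13Z)-8,8-ethylenedioxy-19-hydroxy-17-norlabd-13-en-15-oate, via trialkylborane 28 (not isolated)
Conditions: 9-BBN-H (2.5 equiv), THF, rt; then 27, Pd(dppf)Cl2 (cat.), Ph3As (cat.), Cs2CO3, DMF/H2O, rt
Reagents that add atoms: none
Why: Anti-Markovnikov hydroboration of the vinyl group and B-alkyl Suzuki–Miyaura coupling form C12–C13 with retention of the iodoalkene geometry (13Z), the alcohol being carried as its borinate and freed again by the aqueous base.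

Step 21
Reactants: 29 ketal ester (as named in step 20)
Product: 30 ethyl (13Z)-19-hydroxy-8-oxo-17-norlabd-13-en-15-oate
Conditions: 1 M HCl (aq), THF, rt → 40 °C
Reagents that add atoms: water, O
Why: Acid-catalysed ketal hydrolysis frees the C8 ketone; the C9 side chain is already equatorial, so enolisation under the acid cannot erode C9.

Step 22
Reactants: 30 ketone (as named in step 21)
Product: 31 ethyl (13Z)-19-hydroxylabda-8(17),13-dien-15-oate
Conditions: Zn, CH2Br2, TiCl4, THF (reagent aged at 0–5 °C); then 30, CH2Cl2, 0 °C → rt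
Reagents that add atoms: dibromomethane, BrCBr
Why: Lombardo methylenation uses a non-basic gem-dimetallic methylene reagent that converts hindered, enolisable ketones, tolerates the ester and the free alcohol, and should cause neither C9 epimerisation nor Z/E isomerisation of the enoate.

Step 23
Reactants: 31 ethyl ester (as named in step 22)
Product: 32 (13Z)-19-hydroxylabda-8(17),13-dien-15-oic acid
Conditions: LiOH, THF/MeOH/H2O, 50 °C; then 1 M HCl to pH 4, 0 °C
Reagents that add atoms: lithium hydroxide, [Li+].[OH-]
Why: Saponification of the conjugated ethyl ester; the exocyclic alkene and the trisubstituted Z-alkene are stable to hydroxide.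

Step 24
Reactants: 32 (13Z)-19-hydroxylabda-8(17),13-dien-15-oic acid
Product: 34 (13Z)-19-acetoxylabda-8(17),13-dien-15-oic acid (CNP0360430.3), via mixed anhydride 33 (not isolated)
Conditions: Ac2O, pyridine, rt; then H2O/THF, rt
Reagents that add atoms: acetic anhydride, CC(=O)OC(C)=O
Why: O-acetylation of the primary C19 alcohol; any mixed carboxylic–acetic anhydride formed at C15 is hydrolysed back to the acid by the aqueous pyridine quench.

**Compound list**

1 | 2-hydroxy-6-methylbenzoic acid | Cc1cccc(O)c1C(=O)O | starting material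
2 | methyl 2-hydroxy-6-methylbenzoate | COC(=O)c1c(C)cccc1O | intermediate
3 | methyl 3-bromo-6-hydroxy-2-methylbenzoate | COC(=O)c1c(C)c(Br)ccc1O | intermediate
4 | methyl 3-bromo-6-[(4-methoxybenzyl)oxy]-2-methylbenzoate | COC(=O)c1c(C)c(Br)ccc1OCc1ccc(OC)cc1 | intermediate
5 | methyl 6-[(4-methoxybenzyl)oxy]-2,3-dimethylbenzoate | COC(=O)c1c(C)c(C)ccc1OCc1ccc(OC)cc1 | intermediate
6 | allyl bromide | C=CCBr | starting material
7 | benzylic lithium compound of 5, lithiated at the 2-methyl group (not isolated) | COC(=O)c1c(C[Li])c(C)ccc1OCc1ccc(OC)cc1 | intermediate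
8 | methyl 2-(but-3-en-1-yl)-6-[(4-methoxybenzyl)oxy]-3-methylbenzoate | COC(=O)c1c(CCC=C)c(C)ccc1OCc1ccc(OC)cc1 | intermediate
9 | methyl 6-[(4-methoxybenzyl)oxy]-3-methyl-2-(3-oxobutyl)benzoate | COC(=O)c1c(CCC(C)=O)c(C)ccc1OCc1ccc(OC)cc1 | intermediate
10 | (tert-butyldimethylsilyloxy)acetaldehyde | O=CCO[Si](C)(C)C(C)(C)C | starting material
11 | terminal lithium enolate of 9 (not isolated) | COC(=O)c1c(CCC(=C)O[Li])c(C)ccc1OCc1ccc(OC)cc1 | intermediate
12 | methyl 2-[6-(tert-butyldimethylsilyloxy)-5-hydroxy-3-oxohexyl]-6-[(4-methoxybenzyl)oxy]-3-methylbenzoate, racemic at the carbinol carbon | COC(=O)c1c(CCC(=O)CC(O)CO[Si](C)(C)C(C)(C)C)c(C)ccc1OCc1ccc(OC)cc1 | intermediate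
13 | methanesulfonate of 12 at the secondary hydroxyl, racemic (not isolated) | COC(=O)c1c(CCC(=O)CC(OS(C)(=O)=O)CO[Si](C)(C)C(C)(C)C)c(C)ccc1OCc1ccc(OC)cc1 | intermediate
14 | methyl 2-[(4E)-6-(tert-butyldimethylsilyloxy)-3-oxohex-4-en-1-yl]-6-[(4-methoxybenzyl)oxy]-3-methylbenzoate | COC(=O)c1c(CCC(=O)/C=C/CO[Si](C)(C)C(C)(C)C)c(C)ccc1OCc1ccc(OC)cc1 | intermediate
15 | methyl 2-(2-{2-[(1E)-3-(tert-butyldimethylsilyloxy)prop-1-en-1-yl]-1,3-dioxolan-2-yl}ethyl)-6-[(4-methoxybenzyl)oxy]-3-methylbenzoate | COC(=O)c1c(CCC2(OCCO2)/C=C/CO[Si](C)(C)C(C)(C)C)c(C)ccc1OCc1ccc(OC)cc1 | intermediate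
16 | methyl 2-(2-{2-[(1E)-3-hydroxyprop-1-en-1-yl]-1,3-dioxolan-2-yl}ethyl)-6-[(4-methoxybenzyl)oxy]-3-methylbenzoate | COC(=O)c1c(CCC2(OCCO2)/C=C/CO)c(C)ccc1OCc1ccc(OC)cc1 | intermediate
17 | methyl 2-(2-{2-[(1E)-3-[(methoxycarbonyl)oxy]prop-1-en-1-yl]-1,3-dioxolan-2-yl}ethyl)-6-[(4-methoxybenzyl)oxy]-3-methylbenzoate | COC(=O)c1c(CCC2(OCCO2)/C=C/COC(=O)OC)c(C)ccc1OCc1ccc(OC)cc1 | intermediate
18 | methyl 6-hydroxy-2-(2-{2-[(1E)-3-[(methoxycarbonyl)oxy]prop-1-en-1-yl]-1,3-dioxolan-2-yl}ethyl)-3-methylbenzoate (key-step precursor) | COC(=O)c1c(CCC2(OCCO2)/C=C/COC(=O)OC)c(C)ccc1O | intermediate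
19 | methyl (9R,10R)-8,8-ethylenedioxy-3-oxo-13,14,15,16,17,18-hexanorlabda-1,4,11-trien-19-oate: bicyclic dienone with C3 ketone, C1=C2 and C4=C5, ester on C4, 10β-methyl, 9β-vinyl, C8 dioxolane | O1CCOC12CCC3=C(C(=O)OC)C(=O)C=C[C@]3(C)[C@H]2C=C | intermediate
20 | methyl 8,8-ethylenedioxy-3-oxo-13,14,15,16,17,18-hexanorlabda-4,11-dien-19-oate | O1CCOC12CCC3=C(C(=O)OC)C(=O)CC[C@]3(C)[C@H]2C=C | intermediate
21 | lithium C3–C4 enolate formed from 20 by reduction, 5α-H (not isolated) | O1CCOC12CC[C@H]3C(C(=O)OC)=C(O[Li])CC[C@]3(C)[C@H]2C=C | intermediate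
22 | methyl 8,8-ethylenedioxy-3-oxo-13,14,15,16,17-pentanorlabd-11-en-19-oate (trans-decalin, 4α-CH3, 4β-CO2Me) | O1CCOC12CC[C@H]3[C@@](C)(C(=O)OC)C(=O)CC[C@]3(C)[C@H]2C=C | intermediate
23 | methyl 8,8-ethylenedioxy-3β-hydroxy-13,14,15,16,17-pentanorlabd-11-en-19-oate | O1CCOC12CC[C@H]3[C@@](C)(C(=O)OC)[C@@H](O)CC[C@]3(C)[C@H]2C=C | intermediate
24 | methyl 8,8-ethylenedioxy-3β-[(1H-imidazol-1-ylcarbonothioyl)oxy]-13,14,15,16,17-pentanorlabd-11-en-19-oate | O1CCOC12CC[C@H]3[C@@](C)(C(=O)OC)[C@@H](OC(=S)n4ccnc4)CC[C@]3(C)[C@H]2C=C | intermediate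
25 | methyl 8,8-ethylenedioxy-13,14,15,16,17-pentanorlabd-11-en-19-oate | O1CCOC12CC[C@H]3[C@@](C)(C(=O)OC)CCC[C@]3(C)[C@H]2C=C | intermediate
26 | 8,8-ethylenedioxy-13,14,15,16,17-pentanorlabd-11-en-19-ol | O1CCOC12CC[C@H]3[C@@](C)(CO)CCC[C@]3(C)[C@H]2C=C | intermediate
27 | ethyl (Z)-3-iodobut-2-enoate | C/C(I)=C/C(=O)OCC | starting material
28 | trialkylborane from 26: C12 bound to the boron of 9-borabicyclo[3.3.1]nonane, C19–O as its 9-BBN borinate (not isolated) | O1CCOC12CC[C@H]3[C@@](C)(COB4C5CCCC4CCC5)CCC[C@]3(C)[C@H]2CCB6C7CCCC6CCC7 | intermediate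
29 | ethyl (13Z)-8,8-ethylenedioxy-19-hydroxy-17-norlabd-13-en-15-oate | O1CCOC12CC[C@H]3[C@@](C)(CO)CCC[C@]3(C)[C@H]2CC/C(C)=C\C(=O)OCC | intermediate
30 | ethyl (13Z)-19-hydroxy-8-oxo-17-norlabd-13-en-15-oate | O=C1CC[C@H]2[C@@](C)(CO)CCC[C@]2(C)[C@H]1CC/C(C)=C\C(=O)OCC | intermediate
31 | ethyl (13Z)-19-hydroxylabda-8(17),13-dien-15-oate | C=C1CC[C@H]2[C@@](C)(CO)CCC[C@]2(C)[C@H]1CC/C(C)=C\C(=O)OCC | intermediate
32 | (13Z)-19-hydroxylabda-8(17),13-dien-15-oic acid | C=C1CC[C@H]2[C@@](C)(CO)CCC[C@]2(C)[C@H]1CC/C(C)=C\C(=O)O | intermediate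
33 | mixed anhydride of the 19-acetoxy acid with acetic acid (not isolated) | C=C1CC[C@H]2[C@@](C)(COC(C)=O)CCC[C@]2(C)[C@H]1CC/C(C)=C\C(=O)OC(C)=O | intermediate
34 | (13Z)-19-acetoxylabda-8(17),13-dien-15-oic acid, (4S,5R,9S,10R); CNP0360430.3 | C=C1CC[C@H]2[C@@](C)(COC(C)=O)CCC[C@]2(C)[C@H]1CC/C(C)=C\C(=O)O | target

**Step count and risks**

Total: 24 steps. Longest linear sequence: 24 steps (1 → 34); compounds 6, 10 and 27 are used as purchased.

Most likely to fail:

1. Step 13 (the step labelled as a new method). What may go wrong: the phenoxide may alkylate through the ester-bearing ortho carbon C4 instead of C10; the allyl terminus next to the ketal may be too hindered, so that intermolecular O-allylation wins over ring closure; the C9/C10 diastereocontrol may be poor. Fallback with reversed polarity, built on known reaction types; it sets out from 17 and comes back at 19. Palladium-catalysed silylation of the allylic carbonate with hexamethyldisilane (Pd2(dba)3 cat., DMF, 60 °C) should give the (E)-allylsilane PMB ether F1. DDQ then frees the phenol allylsilane F2. Oxidation of F2 with PhI(OAc)2 in CF3CH2OH at −20 °C (hypervalent-iodine oxidative dearomatisation with an intramolecular allylsilane trap, a Sakurai-type closure) should join C9 to C10 with loss of silicon. In the phenoxonium ion the ester makes C4 the carbon least able to carry positive charge, so the site preference now points to the methyl-bearing para carbon. The product is racemic 19, that is 19 together with the mirror-image dienone F3, which is removed by chromatography on a chiral stationary phase; the route resumes at 19.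

2. Step 14. What may go wrong: hydride transfer to C5 of the doubly activated C4=C5 bond, or reduction of both enone double bonds. Fallback by changing the order of events; it sets out from 19 and comes back at 22. Li/NH3 (t-BuOH, 1 equiv) is applied to the dienone first. It should reduce the ester-bearing C4=C5 bond, the most electron-poor alkene, because protonation at C5 leaves a β-keto ester enolate; MeI then methylates C4 to give the 1-en-3-one keto ester F4. The single enone left in F4 is reduced with [(Ph3P)CuH]6 (or LiBH(s-Bu)3), which gives 22.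

3. Step 9. What may go wrong: migration of the double bond out of conjugation, conjugate addition of the diol, loss of the silyl ether, or stalled conversion of the enone. Fallback by masking the alkene; it sets out from 14 and comes back at 15. Conjugate addition of PhSeH (from PhSeSePh and NaBH4, EtOH, AcOH) should give the β-phenylseleno ketone F5. The now saturated ketone is ketalised (Me3SiOCH2CH2OSiMe3, Me3SiOTf cat., −78 °C) to the β-phenylseleno ketal F6. Oxidation with H2O2/pyridine and selenoxide syn-elimination, which runs away from the oxygen-bearing carbon, should restore the (E)-alkene and give 15.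

Further compounds
F1 | step 13 | methyl 6-[(4-methoxybenzyl)oxy]-3-methyl-2-(2-{2-[(1E)-3-(trimethylsilyl)prop-1-en-1-yl]-1,3-dioxolan-2-yl}ethyl)benzoate | COC(=O)c1c(CCC2(OCCO2)/C=C/C[Si](C)(C)C)c(C)ccc1OCc1ccc(OC)cc1
F2 | step 13 | methyl 6-hydroxy-3-methyl-2-(2-{2-[(1E)-3-(trimethylsilyl)prop-1-en-1-yl]-1,3-dioxolan-2-yl}ethyl)benzoate | COC(=O)c1c(CCC2(OCCO2)/C=C/C[Si](C)(C)C)c(C)ccc1O
F3 | step 13 | mirror-image dienone, methyl (9S,10S)-8,8-ethylenedioxy-3-oxo-13,14,15,16,17,18-hexanorlabda-1,4,11-trien-19-oate (ent-19) | O1CCOC12CCC3=C(C(=O)OC)C(=O)C=C[C@@]3(C)[C@@H]2C=C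
F4 | step 14 | methyl 8,8-ethylenedioxy-3-oxo-13,14,15,16,17-pentanorlabda-1,11-dien-19-oate (1-en-3-one keto ester, 5α-H, 4α-CH3) | O1CCOC12CC[C@H]3[C@@](C)(C(=O)OC)C(=O)C=C[C@]3(C)[C@H]2C=C
F5 | step 9 | methyl 2-[6-(tert-butyldimethylsilyloxy)-3-oxo-5-(phenylselanyl)hexyl]-6-[(4-methoxybenzyl)oxy]-3-methylbenzoate (racemic) | COC(=O)c1c(CCC(=O)CC([Se]c2ccccc2)CO[Si](C)(C)C(C)(C)C)c(C)ccc1OCc1ccc(OC)cc1
F6 | step 9 | methyl 2-(2-{2-[3-(tert-butyldimethylsilyloxy)-2-(phenylselanyl)propyl]-1,3-dioxolan-2-yl}ethyl)-6-[(4-methoxybenzyl)oxy]-3-methylbenzoate (racemic) | COC(=O)c1c(CCC2(OCCO2)CC([Se]c2ccccc2)CO[Si](C)(C)C(C)(C)C)c(C)ccc1OCc1ccc(OC)cc1
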